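**Retrosynthetic overview**
1. Altisin 11 ⇒ pentamethoxyflavone 9 by chelation-directed cleavage of the peri 5-OMe (last step).
2. Pyranone ring of 9 (the only ring built, formed last) ⇒ 1,3-diketone 7 by cyclodehydration (O1–C2 bond).
3. Diketone 7 ⇒ key C–C bond by intermolecular Claisen condensation of the dianion of acetophenone 4 with 2,6-dimethoxybenzoyl chloride 5.
4. Acetophenone 4 ⇒ 1,2,3,5-tetramethoxybenzene 2 (Friedel–Crafts acylation with ortho-demethylation) ⇒ 3,4,5-trimethoxyphenol 1; both benzene rings are bought.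

Assumption: the target SMILES has no stereocentre and no configurationally stable axis (the B-ring is symmetrically 2,6-disubstituted), so altisin is achiral and no enantiocontrol is needed.

**Route**

Step 1
Reactants: 1 3,4,5-trimethoxyphenol
Product: 2 1,2,3,5-tetramethoxybenzene
Conditions: MeI (1.5 equiv), K2CO3 (2 equiv), acetone, reflux, 12 h
Reagents that add atoms: iodomethane, CI
Why: Williamson ether synthesis, in which the only phenoxide is methylated by SN2 on MeI and no stereocentre is involved.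

Step 2
Reactants: 2 1,2,3,5-tetramethoxybenzene
Product: 4 1-(2-hydroxy-3,4,6-trimethoxyphenyl)ethan-1-one, via tetramethoxyacetophenone 3 (not isolated)
Conditions: AcCl (1.2 equiv), AlCl3 (3 equiv), Et2O, 0 °C → rt, 24 h; then ice–water
Reagents that add atoms: acetyl chloride, CC(Cl)=O
Why: Friedel–Crafts acylation at the only kind of free ring position (C4 ≡ C6) gives 3, and AlCl3 chelated to the new carbonyl then cleaves the ortho OMe that is buttressed by the neighbouring 3-OMe (chelation-controlled ether cleavage), the product being held as an aluminium chelate until work-up.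

Step 3
Reactants: 4 1-(2-hydroxy-3,4,6-trimethoxyphenyl)ethan-1-one; 5 2,6-dimethoxybenzoyl chloride
Product: 7 1-(2,6-dimethoxyphenyl)-3-(2-hydroxy-3,4,6-trimethoxyphenyl)propane-1,3-dione, via dilithium dianion 6 (not isolated)
Conditions: LiHMDS (4 equiv), THF, −78 → −10 °C, 2 h; then 5 (1.05 equiv), −78 °C → rt, 12 h; aq. HCl quench
Reagents that add atoms: none
Why: Crossed (intermolecular) Claisen condensation, in which the phenoxide–enolate dianion is C-acylated by a non-enolisable aroyl chloride, excess base deprotonates the diketone to drive the reaction, and any O-acylated material is funnelled to the same diketone by a Baker–Venkataraman shift.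

Step 4
Reactants: 7 1-(2,6-dimethoxyphenyl)-3-(2-hydroxy-3,4,6-trimethoxyphenyl)propane-1,3-dione
Product: 9 2-(2,6-dimethoxyphenyl)-5,7,8-trimethoxy-4H-chromen-4-one, via 2-hydroxyflavanone hemiketal 8 (not isolated)
Conditions: AcOH, H2SO4 (0.5% v/v), 95–100 °C, 2 h
Reagents that add atoms: none
Why: Acid-catalysed cyclodehydration of an o-hydroxyaryl 1,3-diketone, in which the single free phenol adds to the aryl ketone and the racemic hemiketal loses water to give the aromatic γ-pyrone as one regioisomer with no stereocentre left.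

Step 5
Reactants: 9 2-(2,6-dimethoxyphenyl)-5,7,8-trimethoxy-4H-chromen-4-one
Product: 11 altisin (2-(2,6-dimethoxyphenyl)-5-hydroxy-7,8-dimethoxy-4H-chromen-4-one), via dichloroboron chelate 10 (not isolated)
Conditions: BCl3 (1 M in CH2Cl2, 2.5 equiv), CH2Cl2, −78 → 0 °C, 2 h; then H2O
Reagents that add atoms: none
Why: Chelation-directed Lewis-acid ether cleavage, in which BCl3 bridges C4=O and the peri 5-OMe in a six-membered chelate so that only this methyl is lost as MeCl, while the 7-, 8-, 2′- and 6′-OMe groups are not activated at ≤0 °C.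

**Compound list**
1 | 3,4,5-trimethoxyphenol | COc1cc(O)cc(OC)c1OC | starting material
2 | 1,2,3,5-tetramethoxybenzene | COc1cc(OC)c(OC)c(OC)c1 | intermediate
3 | 1-(2,3,4,6-tetramethoxyphenyl)ethan-1-one (not isolated) | CC(=O)c1c(OC)cc(OC)c(OC)c1OC | intermediate
4 | 1-(2-hydroxy-3,4,6-trimethoxyphenyl)ethan-1-one | CC(=O)c1c(OC)cc(OC)c(OC)c1O | intermediate
5 | 2,6-dimethoxybenzoyl chloride | COc1cccc(OC)c1C(Cl)=O | starting material
6 | dilithium phenoxide–enolate of 4 (not isolated) | [Li+].[Li+].C=C([O-])c1c(OC)cc(OC)c(OC)c1[O-] | intermediate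
7 | 1-(2,6-dimethoxyphenyl)-3-(2-hydroxy-3,4,6-trimethoxyphenyl)propane-1,3-dione | COc1cccc(OC)c1C(=O)CC(=O)c1c(OC)cc(OC)c(OC)c1O | intermediate
8 | 2-(2,6-dimethoxyphenyl)-2-hydroxy-5,7,8-trimethoxy-2,3-dihydro-4H-chromen-4-one (racemic, not isolated) | COc1cccc(OC)c1C1(O)CC(=O)c2c(OC)cc(OC)c(OC)c2O1 | intermediate
9 | 2-(2,6-dimethoxyphenyl)-5,7,8-trimethoxy-4H-chromen-4-one | COc1cccc(OC)c1-c1cc(=O)c2c(OC)cc(OC)c(OC)c2o1 | intermediate
10 | 5-O-dichloroboryl chelate of the 5-hydroxyflavone (not isolated) | COc1cccc(OC)c1-c1cc(=O)c2c(OB(Cl)Cl)cc(OC)c(OC)c2o1 | intermediate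
11 | altisin, 2-(2,6-dimethoxyphenyl)-5-hydroxy-7,8-dimethoxy-4H-chromen-4-one | COc1cccc(OC)c1-c1cc(=O)c2c(O)cc(OC)c(OC)c2o1 | target

**Summary**
Total step count: 5. Longest linear sequence: 5 steps (1 → 2 → 4 → 7 → 9 → 11).

**Steps most likely to fail**

Step 2. The risk is cleavage of the wrong ortho methyl ether (6-OMe) or of both, which would lead into the 5,6,7-series. The fallback sets out from 1 and comes back at 11, bypassing steps 2–5. It makes the two carbonyl-ortho oxygens chemically different instead of relying on selective cleavage. C-Acetylation of 1 (AcOH, BF3·OEt2, 90 °C) gives 1-(6-hydroxy-2,3,4-trimethoxyphenyl)ethan-1-one F1. Tosylation (TsCl, Et3N, DMAP, CH2Cl2) gives 2-acetyl-3,4,5-trimethoxyphenyl 4-methylbenzenesulfonate F2. BCl3 (CH2Cl2, −78 → 0 °C) can now cleave only one carbonyl-ortho methyl ether and gives 2-acetyl-3-hydroxy-4,5-dimethoxyphenyl 4-methylbenzenesulfonate F3. Claisen condensation with 5 under the step 3 conditions gives 2-[3-(2,6-dimethoxyphenyl)-3-oxopropanoyl]-3-hydroxy-4,5-dimethoxyphenyl 4-methylbenzenesulfonate F4. Cyclodehydration under the step 4 conditions gives 2-(2,6-dimethoxyphenyl)-7,8-dimethoxy-4-oxo-4H-chromen-5-yl 4-methylbenzenesulfonate F5. Sulfonate cleavage (KOH, aq. MeOH–THF, 40 °C, then acidification) gives 11.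

Step 3. The risk is sluggish or O-selective acylation by the di-ortho-substituted acid chloride. The fallback sets out from 4 and comes back at 9. It replaces the acylation by a Claisen–Schmidt aldol condensation with purchased 2,6-dimethoxybenzaldehyde (COc1cccc(OC)c1C=O; KOH, EtOH, rt). This gives (E)-3-(2,6-dimethoxyphenyl)-1-(2-hydroxy-3,4,6-trimethoxyphenyl)prop-2-en-1-one F6. Oxidative cyclisation of this chalcone (cat. I2, DMSO, 130 °C) gives 9.

Step 5. The risk is incomplete reaction or additional loss of the 8-OMe. The fallback sets out from 9 and comes back at 11. It replaces selective cleavage by exhaustive cleavage and selective re-alkylation. BBr3 (excess, CH2Cl2, −78 °C → rt) gives 2-(2,6-dihydroxyphenyl)-5,7,8-trihydroxy-4H-chromen-4-one F7. Methylation with Me2SO4 (4.1 equiv), K2CO3, acetone, reflux under N2 then caps the four free phenols. The hydrogen-bonded 5-OH is the least nucleophilic and is left, giving 11.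

**Further compounds**
F1 | step 2 | 1-(6-hydroxy-2,3,4-trimethoxyphenyl)ethan-1-one | CC(=O)c1c(O)cc(OC)c(OC)c1OC
F2 | step 2 | 2-acetyl-3,4,5-trimethoxyphenyl 4-methylbenzenesulfonate | CC(=O)c1c(OS(=O)(=O)c2ccc(C)cc2)cc(OC)c(OC)c1OC
F3 | step 2 | 2-acetyl-3-hydroxy-4,5-dimethoxyphenyl 4-methylbenzenesulfonate | CC(=O)c1c(OS(=O)(=O)c2ccc(C)cc2)cc(OC)c(OC)c1O
F4 | step 2 | 2-[3-(2,6-dimethoxyphenyl)-3-oxopropanoyl]-3-hydroxy-4,5-dimethoxyphenyl 4-methylbenzenesulfonate | COc1cccc(OC)c1C(=O)CC(=O)c1c(OS(=O)(=O)c2ccc(C)cc2)cc(OC)c(OC)c1O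
F5 | step 2 | 2-(2,6-dimethoxyphenyl)-7,8-dimethoxy-4-oxo-4H-chromen-5-yl 4-methylbenzenesulfonate | COc1cccc(OC)c1-c1cc(=O)c2c(OS(=O)(=O)c3ccc(C)cc3)cc(OC)c(OC)c2o1
F6 | step 3 | (E)-3-(2,6-dimethoxyphenyl)-1-(2-hydroxy-3,4,6-trimethoxyphenyl)prop-2-en-1-one | COc1cccc(OC)c1/C=C/C(=O)c1c(OC)cc(OC)c(OC)c1O
F7 | step 5 | 2-(2,6-dihydroxyphenyl)-5,7,8-trihydroxy-4H-chromen-4-one | Oc1cccc(O)c1-c1cc(=O)c2c(O)cc(O)c(O)c2o1
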